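## Structural features

The target has two benzene rings joined by a single ether oxygen, from C6 of ring A to C1' of ring B. There is no other ring and no stereocenter, so no stereochemical relationships arise, and the prenyl alkene has two identical methyl groups and therefore no geometry.

Ring A is a 1,2,3,4-tetrasubstituted salicylic acid: CO2H at C1, OH at C2, prenyl at C3 and the ether oxygen at C6. Ring B carries the ether oxygen at C1', a free OH at C2', a methyl at C4' and a hydroxymethyl at C6'.

The fragile groups are:
- the prenyl group ortho to a phenol, which adds the phenol under acid to give a chroman and does not survive hydrogenolysis or electrophilic oxidants;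
- the benzylic alcohol of ring B;
- the 2,6-dioxygenated benzoic acid, which decarboxylates in hot acid.

The real difficulty is the ether link. Its oxygen sits between a carbon ortho to the carboxyl on ring A and a carbon on ring B whose two ortho positions are both substituted, so direct aryl-oxygen coupling would be hindered. Two carboxyl-derived carbons (C1 acid, C6' alcohol) and three hydroxyls must also be told apart.

The key step uses the fact that ring B (C1' with its ether oxygen, C2' with its hydroxyl, C3'-H, C4'-CH3, C5'-H, C6' with a carboxyl-level carbon) maps onto C3, C4, C5 and C6 of a 3-aryloxy-6-methyl-2-pyrone-4-carboxylate plus a two-carbon ketene equivalent that supplies C2' (with its oxygen) and C3'.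

## Logic of the disconnections

22 from 20. No skeletal bond is cut. The acyl-oxygen bond of the ring A methyl ester and the O-CH2 bond of the C2 acetal are restored. The free salicylic acid with its prenylphenol could not pass through acylation, cycloaddition and hydride steps. The demand on the forward step is hydrolysis of an ester flanked by two ortho oxygens (through 21), and an acid stage mild enough that the freed phenol does not add to the prenyl alkene and the benzylic alcohol does not ionise.

20 from 19. The C6' hydroxymethyl is taken back to the ethyl ester. That ester is the carbon that activated the pyrone, so it costs nothing extra. The forward step must reduce one of two aryl esters; the ring B ester has one ortho neighbour and the ring A ester has two.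

19 from 14 and 15. Ring B is opened at C1'-C2' and C3'-C4'. This removes a whole benzene ring and leaves the ether oxygen on a pyrone carbon that was made from an sp3 O-CH2 unit, so no hindered aryl-oxygen bond is ever formed. The forward step needs one orientation of a ketene acetal across C3 and C6 of 14 and no acidic proton in 14; that is why the ring A phenol is capped.

14 from 10 and 11. The pyrone is cut at its C3=C4 double bond and its lactone acyl-oxygen bond. This exposes an aryloxyacetic acid and a commercial diketo ester. The forward step must put the acyl group on the oxygen derived from the acetyl group of 11 and condense the OCH2 with the keto-ester carbonyl. It must also avoid Dieckmann closure of the same CH2 onto the ring A ester, so only amine bases are used.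

10 from 9 from 8. The acid is taken back to a methyl ester and the acetal to the free phenol. An acid-labile ester on the acetic acid arm would need conditions that strip the acetal and cyclise the prenylphenol, so that arm is carried as a methyl ester. Cold hydroxide cleaves it while the shielded benzoate stays intact. The acetal is installed with an amine base for the Dieckmann reason above.

8 from 6 from 5 from 3 and 4. The C3-prenyl bond is cut by a retro-[3,3] shift to the 1,1-dimethylallyl ether, then back through the propargyl ether to the phenol and the tertiary propargylic chloride. C1 is blocked by the ester, so the rearrangement can only deliver to C3. The forward sequence needs etherification of a hydrogen-bonded phenol at a tertiary carbon and a semihydrogenation that stops at the alkene.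

3 from 1 and 2. The O-CH2 bond is cut. This is the bond that becomes the diaryl ether oxygen-carbon bond of ring B. The forward step needs mono-alkylation of a symmetrical diphenol, helped by the hydrogen bond that deactivates the second hydroxyl once the first is alkylated.

## Other disconnections considered

Alternative 1: Ring A is cut at C1-C2, C5-C6 and C2-C3, leaving diazo ketone A2 and aryl alkynyl ether A3.
- Forward key step: irradiation of A2 should cause Wolff rearrangement to vinylketene A4. A4 adds [2+2] to the electron-rich alkyne of A3; four-electron ring opening, six-electron electrocyclisation and tautomerisation then give phenol A1.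
- In favour: all four contiguous substituents of ring A are placed by connectivity, the medium is neutral, and the ether oxygen is never joined to a hindered arene.
- Against: A3 needs the differentiated catechol A5 (several steps) followed by ynol ether chemistry through a dichlorovinyl ether. A2 is a skipped diene carrying a diazo ketone, and its trisubstituted alkene can intercept the carbene or the ketene. C1 arrives as an acetal, so the end game needs acetal hydrolysis, aldehyde-to-acid oxidation next to two electron-rich rings and a prenyl group, and removal of silyl and acetal groups.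
- Comparison: on structure it is the equal of the chosen plan, since both fix the ring A pattern without ambiguity. On mechanism it is the better, because its regiochemistry rests on one strong polarity match of ketene and ynol ether, whereas the pyrone orientation rests on a balance of substituent effects. On step economy it is clearly worse: about four operations after the key step against two, more protecting groups, and an estimated total well above ten.

Alternative 2: The cut is at the O-C6 bond and the C1-CO2H bond; no ring is formed.
- Forward key step: CsF converts silyl triflate A7 to aryne A8. The cesium salt of A5 adds at the aryne carbon remote from the acetal oxygen, and the aryl anion is carboxylated by CO2 to give A6.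
- In favour: it is the most convergent plan, the carboxyl arrives at the acid oxidation level, and only acetal and silyl removal remain. On convergence and length of the end game it is the better of the two. Aryne additions are also little affected by ortho substituents on the nucleophile.
- Against: the aryl anion must meet CO2 before any proton source. The phenoxide equilibrates with its aryl carbonate under CO2, which lowers its concentration. The prenyl alkenes are ene partners for an aryne. The capture sequence is well established for nitrogen nucleophiles and would be an extrapolation for a hindered phenoxide. A7 (contiguous silyl, triflate, acetal and prenyl) and A5 each need about five or six steps.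
- Comparison: on structure it makes the hindered aryl-oxygen bond directly, which the chosen plan avoids. On mechanism it needs two intermolecular captures of short-lived species, against one thermal cycloaddition followed by unimolecular steps. On step economy its longest linear sequence could be shorter, but its total count is estimated higher.

Alternative 3: Ring A is cut at C1-C6 and C3-C4, leaving ynal A10 and keto ester A11.
- Forward key step: under mild base the mono-anion of A11 adds through its central carbon to the aryloxy-bearing alkyne carbon of A10. The gamma carbon then closes on the aldehyde, and dehydration gives salicylate A9.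
- In favour: ring A arrives with the ester at C1, the free hydroxyl at C2 and the prenyl at C3, which is the equal of the chosen plan in oxidation level. A11 is one step from methyl acetoacetate. The salicylate ester of A9 is less shielded than the ester of 20, a small advantage in the final hydrolysis.
- Against: A10 is a push-pull alkyne. The carbon that is attacked carries the aryloxy group, which after addition is the leaving group of a vinylogous ester, so a second addition-elimination can expel the phenoxide of A5 and sever the ether. Direct attack on the aldehyde would reverse the ring orientation. A mono-anion is nucleophilic at the central carbon and at oxygen, not at the gamma carbon, so closure to a pyran competes with the aldol. A10 needs A5 plus ynol ether formation and formylation, and it is fragile.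
- Comparison: on structure it is equal (ring A built with the right pattern, ether oxygen on an sp carbon). On mechanism it is weaker, because the chemoselectivity of the annulation is less secure than the orientation of the pyrone cycloaddition. On step economy the end game is similar, but the preparation of A5 and A10 makes the total longer.

Key step: step 8

Assumptions and corrections to the plan:
- 1,1-Bis(trimethylsilyloxy)ethene (15) is treated as a purchasable reagent; otherwise it is one step from trimethylsilyl acetate, LiN(iPr)2 and Me3SiCl.
- The acetic acid arm is carried as a methyl ester, not a tert-butyl ester, because an acid-labile ester could not be removed in the presence of the MOM ether and the prenylphenol.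
- The propargyl ether is semihydrogenated before the Claisen step; rearranged directly it would give a chromene.

Step 1
Reactants: 1 methyl 2,6-dihydroxybenzoate; 2 methyl bromoacetate
Product: 3 methyl 2-hydroxy-6-(2-methoxy-2-oxoethoxy)benzoate
Conditions: 2 (1.05 equiv), K2CO3 (1.2 equiv), acetone, 50 °C
Reagents that add atoms: none
Why: Williamson ether synthesis; after the first alkylation the remaining hydroxyl is locked in a hydrogen bond to the ester carbonyl and is much less nucleophilic, so mono-alkylation should dominate, and K2CO3 in acetone is too weak to start a Dieckmann closure.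

Step 2
Reactants: 3 methyl 2-hydroxy-6-(2-methoxy-2-oxoethoxy)benzoate; 4 3-chloro-3-methylbut-1-yne
Product: 5 methyl 2-(2-methoxy-2-oxoethoxy)-6-[(2-methylbut-3-yn-2-yl)oxy]benzoate
Conditions: 4 (2 equiv), DBU, CuCl2 (1 mol %), MeCN, 0 °C to rt
Reagents that add atoms: none
Why: Copper-catalysed propargylic etherification; the copper acetylide of 4 ionises to an allenylidene-type electrophile that the phenoxide captures at the tertiary carbon, a pathway that needs no SN2 geometry and tolerates hydrogen-bonded phenols.

Step 3
Reactants: 5 methyl 2-(2-methoxy-2-oxoethoxy)-6-[(2-methylbut-3-yn-2-yl)oxy]benzoate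
Product: 6 methyl 2-(2-methoxy-2-oxoethoxy)-6-[(2-methylbut-3-en-2-yl)oxy]benzoate
Conditions: H2 (1 atm, 1 equiv uptake), Pd/CaCO3 poisoned with Pb(OAc)2, quinoline, EtOAc, rt
Reagents that add atoms: none
Why: Semihydrogenation of a terminal alkyne over lead-poisoned palladium stops at the alkene; esters and the aryl ether are inert.

Step 4
Reactants: 6 methyl 2-(2-methoxy-2-oxoethoxy)-6-[(2-methylbut-3-en-2-yl)oxy]benzoate
Product: 8 methyl 2-hydroxy-6-(2-methoxy-2-oxoethoxy)-3-(3-methylbut-2-en-1-yl)benzoate, via Claisen dienone 7 (not isolated)
Conditions: PhNEt2, 130 °C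
Reagents that add atoms: none
Why: Aromatic Claisen rearrangement; the [3,3] shift delivers the allyl terminus to C3, the only free ortho carbon, turning the 1,1-dimethylallyl group into prenyl; dienone 7 tautomerises to the phenol, and the basic aniline solvent suppresses acid-catalysed chroman formation.

Step 5
Reactants: 8 methyl 2-hydroxy-6-(2-methoxy-2-oxoethoxy)-3-(3-methylbut-2-en-1-yl)benzoate
Product: 9 methyl 2-(methoxymethoxy)-6-(2-methoxy-2-oxoethoxy)-3-(3-methylbut-2-en-1-yl)benzoate
Conditions: MOMCl, iPr2NEt, Bu4NI (cat.), CH2Cl2, 0 to 40 °C
Reagents that add atoms: chloromethyl methyl ether, COCCl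
Why: O-Alkylation of the hindered, hydrogen-bonded phenol by a highly electrophilic chloromethyl ether under iodide catalysis; an amine base is used because a hydride or alkoxide base would enolise the aryloxyacetate and close it onto the ring A ester (Dieckmann).

Step 6
Reactants: 9 methyl 2-(methoxymethoxy)-6-(2-methoxy-2-oxoethoxy)-3-(3-methylbut-2-en-1-yl)benzoate
Product: 10 [3-(methoxymethoxy)-2-(methoxycarbonyl)-4-(3-methylbut-2-en-1-yl)phenoxy]acetic acid
Conditions: LiOH·H2O (1.2 equiv), THF/H2O, 0 °C; then 1 M HCl to pH 4, 0 °C
Reagents that add atoms: lithium hydroxide, [Li+].[OH-]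
Why: Chemoselective saponification; the alpha-aryloxy acetate is unhindered and inductively activated, while the benzoate is shielded by two ortho substituents, and the acetal and prenyl groups are inert to cold hydroxide.

Step 7
Reactants: 10 [3-(methoxymethoxy)-2-(methoxycarbonyl)-4-(3-methylbut-2-en-1-yl)phenoxy]acetic acid; 11 ethyl 2,4-dioxopentanoate
Product: 14 ethyl 3-[3-(methoxymethoxy)-2-(methoxycarbonyl)-4-(3-methylbut-2-en-1-yl)phenoxy]-6-methyl-2-oxo-2H-pyran-4-carboxylate, via aryloxyacetyl chloride 12 (not isolated), via enol ester 13 (not isolated)
Conditions: Me2C=C(Cl)NMe2 (1.1 equiv), CH2Cl2, 0 °C; then added to 11, Et3N, CH2Cl2, -20 to 0 °C; then DBU, 4 Å MS, 0 °C to rt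
Reagents that add atoms: none
Why: Neutral acid chloride formation spares the acetal; the triethylammonium enolate of 11 is O-acylated to enol ester 13, and DBU then effects intramolecular Knoevenagel (aldol) condensation of the activated OCH2 onto the keto-ester carbonyl with E1cB loss of water, the open-chain counterpart of the coumarin synthesis from O-acyl salicyl ketones. Acyl shifts between the two enol oxygens are fast under base, and closure onto the far more electrophilic alpha-keto ester carbonyl should outrun closure onto the methyl ketone of the other isomer, which directs the ester to C4 and the methyl to C6.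

Step 8
Reactants: 14 ethyl 3-[3-(methoxymethoxy)-2-(methoxycarbonyl)-4-(3-methylbut-2-en-1-yl)phenoxy]-6-methyl-2-oxo-2H-pyran-4-carboxylate; 15 1,1-bis(trimethylsilyloxy)ethene
Product: 19 methyl 6-[2-(ethoxycarbonyl)-6-hydroxy-4-methylphenoxy]-2-(methoxymethoxy)-3-(3-methylbut-2-en-1-yl)benzoate, via bridged lactone cycloadduct 16 (not isolated), via bis(silyloxy)cyclohexadiene 17 (not isolated), via aryl trimethylsilyl ether 18 (not isolated)
Conditions: 15 (5 equiv), toluene, 110 °C, sealed tube; then 10% aq. citric acid/THF, rt
Reagents that add atoms: none
Why: The electron-rich ketene acetal adds across C3 and C6 of the electron-poor pyrone in an inverse-demand Diels-Alder reaction, probably asynchronous, with its CH2 terminus bonding first to C6 and the acetal carbon then to C3, to give bridged lactone 16. Cycloreversion expels CO2 to give cyclohexadiene 17, 1,2-elimination of Me3SiOH aromatises it to silyl ether 18, and the citric acid work-up frees phenol 19. The closest known reaction type is the cycloaddition of 2-pyrone carboxylates with 1,1-dialkoxyethenes or 1,1-disilyloxyethenes that ends in an aryl ether or phenol after loss of CO2 and of one oxygen substituent. Ring B is closed by the intermolecular [4+2] step, which forms C1'-C2' and C3'-C4', and becomes aromatic by retro-[4+2] and elimination. The two bridgehead stereocenters of 16 are erased on aromatisation, so no facial or endo/exo control is needed. The selectivity required is regiochemical: C6 is the vinylogous acyl carbon of the dienyl lactone and carries only a methyl group, whereas C3 carries the aryloxy donor, which offsets the pull of the C4 ester on that carbon (a beta-aryloxy acrylate is a vinylogous carbonate) and, with the flanking carbonyls, hinders approach of the CH2 terminus. The two silyloxy groups are equivalent, so elimination can give only one aryl silyl ether, and the acetal cap on ring A leaves no proton to destroy the ketene acetal.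

Step 9
Reactants: 19 methyl 6-[2-(ethoxycarbonyl)-6-hydroxy-4-methylphenoxy]-2-(methoxymethoxy)-3-(3-methylbut-2-en-1-yl)benzoate
Product: 20 methyl 6-[2-hydroxy-6-(hydroxymethyl)-4-methylphenoxy]-2-(methoxymethoxy)-3-(3-methylbut-2-en-1-yl)benzoate
Conditions: LiBH4 (3 equiv), THF, 0 °C to rt; aq. NH4Cl
Reagents that add atoms: none
Why: Lithium-assisted borohydride reduction of an ester; the ring B ester has one ortho neighbour whereas the ring A ester is shielded by two, and the phenoxide formed first is meta to the ring B ester and does not deactivate it; the alkene, acetal and diaryl ether are inert.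

Step 10
Reactants: 20 methyl 6-[2-hydroxy-6-(hydroxymethyl)-4-methylphenoxy]-2-(methoxymethoxy)-3-(3-methylbut-2-en-1-yl)benzoate
Product: 22 2-hydroxy-6-[2-hydroxy-6-(hydroxymethyl)-4-methylphenoxy]-3-(3-methylbut-2-en-1-yl)benzoic acid, via MOM-protected benzoic acid 21 (not isolated)
Conditions: KOH (6 equiv), MeOH/H2O 3:1, 65 °C, argon; then 0 °C, 3 M HCl to pH 1, rt
Reagents that add atoms: potassium hydroxide, [K+].[OH-]
Why: Hot hydroxide cleaves the shielded methyl ester by acyl substitution while the phenoxide, alkene and acetal are stable to base; acidifying the same pot hydrolyses the MOM acetal, which is assisted by the neighbouring carboxylic acid, so room temperature and short exposure should suffice without adding the phenol to the prenyl alkene.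

## Compound list

1 | methyl 2,6-dihydroxybenzoate | COC(=O)c1c(O)cccc1O | starting material
2 | methyl bromoacetate | COC(=O)CBr | starting material
3 | methyl 2-hydroxy-6-(2-methoxy-2-oxoethoxy)benzoate | COC(=O)COc1cccc(O)c1C(=O)OC | intermediate
4 | 3-chloro-3-methylbut-1-yne | CC(C)(Cl)C#C | starting material
5 | methyl 2-(2-methoxy-2-oxoethoxy)-6-[(2-methylbut-3-yn-2-yl)oxy]benzoate | COC(=O)COc1cccc(OC(C)(C)C#C)c1C(=O)OC | intermediate
6 | methyl 2-(2-methoxy-2-oxoethoxy)-6-[(2-methylbut-3-en-2-yl)oxy]benzoate | COC(=O)COc1cccc(OC(C)(C)C=C)c1C(=O)OC | intermediate
7 | methyl 2-(2-methoxy-2-oxoethoxy)-5-(3-methylbut-2-en-1-yl)-6-oxocyclohexa-1,3-diene-1-carboxylate (racemic, not isolated) | COC(=O)COC1=C(C(=O)OC)C(=O)C(CC=C(C)C)C=C1 | intermediate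
8 | methyl 2-hydroxy-6-(2-methoxy-2-oxoethoxy)-3-(3-methylbut-2-en-1-yl)benzoate | COC(=O)COc1ccc(CC=C(C)C)c(O)c1C(=O)OC | intermediate
9 | methyl 2-(methoxymethoxy)-6-(2-methoxy-2-oxoethoxy)-3-(3-methylbut-2-en-1-yl)benzoate | COC(=O)COc1ccc(CC=C(C)C)c(OCOC)c1C(=O)OC | intermediate
10 | [3-(methoxymethoxy)-2-(methoxycarbonyl)-4-(3-methylbut-2-en-1-yl)phenoxy]acetic acid | OC(=O)COc1ccc(CC=C(C)C)c(OCOC)c1C(=O)OC | intermediate
11 | ethyl 2,4-dioxopentanoate | CCOC(=O)C(=O)CC(C)=O | starting material
12 | methyl 6-(2-chloro-2-oxoethoxy)-2-(methoxymethoxy)-3-(3-methylbut-2-en-1-yl)benzoate (not isolated) | ClC(=O)COc1ccc(CC=C(C)C)c(OCOC)c1C(=O)OC | intermediate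
13 | ethyl (3Z)-4-({[3-(methoxymethoxy)-2-(methoxycarbonyl)-4-(3-methylbut-2-en-1-yl)phenoxy]acetyl}oxy)-2-oxopent-3-enoate (not isolated) | CCOC(=O)C(=O)/C=C(/C)OC(=O)COc1ccc(CC=C(C)C)c(OCOC)c1C(=O)OC | intermediate
14 | ethyl 3-[3-(methoxymethoxy)-2-(methoxycarbonyl)-4-(3-methylbut-2-en-1-yl)phenoxy]-6-methyl-2-oxo-2H-pyran-4-carboxylate | COCOc1c(CC=C(C)C)ccc(Oc2c(C(=O)OCC)cc(C)oc2=O)c1C(=O)OC | intermediate
15 | 1,1-bis(trimethylsilyloxy)ethene | C=C(O[Si](C)(C)C)O[Si](C)(C)C | starting material
16 | ethyl 4-[3-(methoxymethoxy)-2-(methoxycarbonyl)-4-(3-methylbut-2-en-1-yl)phenoxy]-1-methyl-3-oxo-5,5-bis(trimethylsilyloxy)-2-oxabicyclo[2.2.2]oct-7-ene-8-carboxylate (racemic, not isolated) | CC12OC(=O)C(Oc3ccc(CC=C(C)C)c(OCOC)c3C(=O)OC)(C(C(=O)OCC)=C1)C(O[Si](C)(C)C)(O[Si](C)(C)C)C2 | intermediate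
17 | ethyl 2-[3-(methoxymethoxy)-2-(methoxycarbonyl)-4-(3-methylbut-2-en-1-yl)phenoxy]-5-methyl-3,3-bis(trimethylsilyloxy)cyclohexa-1,5-diene-1-carboxylate (not isolated) | CCOC(=O)C1=C(Oc2ccc(CC=C(C)C)c(OCOC)c2C(=O)OC)C(O[Si](C)(C)C)(O[Si](C)(C)C)CC(C)=C1 | intermediate
18 | methyl 6-[2-(ethoxycarbonyl)-4-methyl-6-(trimethylsilyloxy)phenoxy]-2-(methoxymethoxy)-3-(3-methylbut-2-en-1-yl)benzoate (not isolated) | CCOC(=O)c1cc(C)cc(O[Si](C)(C)C)c1Oc1ccc(CC=C(C)C)c(OCOC)c1C(=O)OC | intermediate
19 | methyl 6-[2-(ethoxycarbonyl)-6-hydroxy-4-methylphenoxy]-2-(methoxymethoxy)-3-(3-methylbut-2-en-1-yl)benzoate | COCOc1c(CC=C(C)C)ccc(Oc2c(O)cc(C)cc2C(=O)OCC)c1C(=O)OC | intermediate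
20 | methyl 6-[2-hydroxy-6-(hydroxymethyl)-4-methylphenoxy]-2-(methoxymethoxy)-3-(3-methylbut-2-en-1-yl)benzoate | COCOc1c(CC=C(C)C)ccc(Oc2c(O)cc(C)cc2CO)c1C(=O)OC | intermediate
21 | 6-[2-hydroxy-6-(hydroxymethyl)-4-methylphenoxy]-2-(methoxymethoxy)-3-(3-methylbut-2-en-1-yl)benzoic acid (not isolated) | COCOc1c(CC=C(C)C)ccc(Oc2c(O)cc(C)cc2CO)c1C(=O)O | intermediate
22 | 2-hydroxy-6-[2-hydroxy-6-(hydroxymethyl)-4-methylphenoxy]-3-(3-methylbut-2-en-1-yl)benzoic acid | CC(C)=CCc1ccc(Oc2c(O)cc(C)cc2CO)c(C(=O)O)c1O | target

## Step count and least certain steps

Total step count: 10. Longest linear sequence: 10 steps (1 to 22); compounds 2, 4, 11 and 15 are purchased.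

Step 8 (key step). The most likely failure is a slow cycloaddition onto a pyrone whose C3 carries a donor, during which the thermally labile bis(trimethylsilyl) ketene acetal is consumed by oxygen-to-carbon silyl migration or protonolysis. A second failure is leakage to the reverse orientation, because the C4 ester activates C3. The fallback answers the first failure: from 14, the cycloaddition is run with the more robust 1,1-bis(tert-butyldimethylsilyloxy)ethene (mesitylene, 140 °C) to give methyl 6-[2-(tert-butyldimethylsilyloxy)-6-(ethoxycarbonyl)-4-methylphenoxy]-2-(methoxymethoxy)-3-(3-methylbut-2-en-1-yl)benzoate F1, which is isolated and desilylated with Bu4NF buffered with AcOH to return to the route at 19. The orientation itself is intrinsic to the disconnection and is argued from polarisation and sterics only.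

Step 7. Acylation may settle on the wrong enol oxygen of 11 and be followed by closure onto the methyl ketone, which would give the regioisomeric pyrone; base may also cause acyl transfer to carbon. The fallback fixes the position of the acyloxy group by construction. Ethyl 2-oxopent-3-ynoate F2 is made from CH3C≡CMgBr and diethyl oxalate at -78 °C. Acid 10 is added to F2 in conjugate fashion (DABCO cat., CH2Cl2), which places the carboxylate on the methyl-bearing carbon and gives 13 together with its geometric isomer ethyl (3E)-4-({[3-(methoxymethoxy)-2-(methoxycarbonyl)-4-(3-methylbut-2-en-1-yl)phenoxy]acetyl}oxy)-2-oxopent-3-enoate F3. The amine equilibrates F3 with 13 by addition-elimination, and DBU closes 13 as before, returning to the route at 14.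

Step 9. Chemoselectivity may be lost through hydride attack on the ring A ester, either directly or after the ring B phenoxide has transesterified onto it. The fallback separates the two carboxyl carbons by functional class and not by rate of hydride attack. From 19, LiOH in THF/H2O at rt to 40 °C hydrolyses only the less hindered ethyl ester to 3-hydroxy-2-[3-(methoxymethoxy)-2-(methoxycarbonyl)-4-(3-methylbut-2-en-1-yl)phenoxy]-5-methylbenzoic acid F4. Isobutyl chloroformate and N-methylmorpholine at -15 °C convert F4 to the mixed carbonic anhydride F5, and NaBH4 in THF/H2O at 0 °C reduces F5 to the benzylic alcohol, returning to the route at 20.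

Step 10. The hydrolysis of the doubly ortho-substituted ester may be incomplete, and in the acid stage the freed phenol may add to the prenyl alkene or the benzylic alcohol may ionise. The fallback reverses the order so that the last operation is basic and no mineral acid stage is needed. From 20, pyridinium p-toluenesulfonate in tert-butanol at 80 °C removes the acetal by transacetalisation to give methyl 2-hydroxy-6-[2-hydroxy-6-(hydroxymethyl)-4-methylphenoxy]-3-(3-methylbut-2-en-1-yl)benzoate F6. KOH in aqueous MeOH at 70 °C then hydrolyses this salicylate ester, and cold acidification only to pH 3 returns to the route at 22.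

Step 2. Etherification of the hydrogen-bonded phenol at a tertiary carbon may be sluggish, with elimination of 4 to the enyne taking over. The fallback goes from 3 directly to 6, bypassing 5: allylic etherification with tert-butyl 2-methylbut-3-en-2-yl carbonate and Pd(PPh3)4 (zerovalent palladium) in THF at 0 °C, which forms the branched 1,1-dimethylallyl ether under kinetic control. It makes no new compound (F0).

## Further compounds

F1 | step 8 | methyl 6-[2-(tert-butyldimethylsilyloxy)-6-(ethoxycarbonyl)-4-methylphenoxy]-2-(methoxymethoxy)-3-(3-methylbut-2-en-1-yl)benzoate | CCOC(=O)c1cc(C)cc(O[Si](C)(C)C(C)(C)C)c1Oc1ccc(CC=C(C)C)c(OCOC)c1C(=O)OC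
F2 | step 7 | ethyl 2-oxopent-3-ynoate | CCOC(=O)C(=O)C#CC
F3 | step 7 | ethyl (3E)-4-({[3-(methoxymethoxy)-2-(methoxycarbonyl)-4-(3-methylbut-2-en-1-yl)phenoxy]acetyl}oxy)-2-oxopent-3-enoate | CCOC(=O)C(=O)/C=C(\C)OC(=O)COc1ccc(CC=C(C)C)c(OCOC)c1C(=O)OC
F4 | step 9 | 3-hydroxy-2-[3-(methoxymethoxy)-2-(methoxycarbonyl)-4-(3-methylbut-2-en-1-yl)phenoxy]-5-methylbenzoic acid | COCOc1c(CC=C(C)C)ccc(Oc2c(O)cc(C)cc2C(=O)O)c1C(=O)OC
F5 | step 9 | 3-hydroxy-2-[3-(methoxymethoxy)-2-(methoxycarbonyl)-4-(3-methylbut-2-en-1-yl)phenoxy]-5-methylbenzoic isobutyl carbonic anhydride | COCOc1c(CC=C(C)C)ccc(Oc2c(O)cc(C)cc2C(=O)OC(=O)OCC(C)C)c1C(=O)OC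
F6 | step 10 | methyl 2-hydroxy-6-[2-hydroxy-6-(hydroxymethyl)-4-methylphenoxy]-3-(3-methylbut-2-en-1-yl)benzoate | COC(=O)c1c(O)c(CC=C(C)C)ccc1Oc1c(O)cc(C)cc1CO
F0 | step 2 | none | none
A1 | alternative 1 | 2-(diethoxymethyl)-3-[2-({[tert-butyl(dimethyl)silyl]oxy}methyl)-6-(methoxymethoxy)-4-methylphenoxy]-6-(3-methylbut-2-en-1-yl)phenol | CCOC(OCC)c1c(O)c(CC=C(C)C)ccc1Oc1c(OCOC)cc(C)cc1CO[Si](C)(C)C(C)(C)C
A2 | alternative 1 | (3E)-1-diazo-7-methylocta-3,6-dien-2-one | CC(C)=CC/C=C/C(=O)C=[N+]=[N-]
A3 | alternative 1 | tert-butyl({2-[(3,3-diethoxyprop-1-yn-1-yl)oxy]-3-(methoxymethoxy)-5-methylphenyl}methoxy)dimethylsilane | CCOC(OCC)C#COc1c(OCOC)cc(C)cc1CO[Si](C)(C)C(C)(C)C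
A4 | alternative 1 | (3E)-7-methylocta-1,3,6-trien-1-one | CC(C)=CC/C=C/C=C=O
A5 | alternative 1 | 2-({[tert-butyl(dimethyl)silyl]oxy}methyl)-6-(methoxymethoxy)-4-methylphenol | Oc1c(OCOC)cc(C)cc1CO[Si](C)(C)C(C)(C)C
A6 | alternative 2 | 6-[2-({[tert-butyl(dimethyl)silyl]oxy}methyl)-6-(methoxymethoxy)-4-methylphenoxy]-2-(methoxymethoxy)-3-(3-methylbut-2-en-1-yl)benzoic acid | CC(C)=CCc1ccc(Oc2c(OCOC)cc(C)cc2CO[Si](C)(C)C(C)(C)C)c(C(=O)O)c1OCOC
A7 | alternative 2 | 2-(methoxymethoxy)-3-(3-methylbut-2-en-1-yl)-6-(trimethylsilyl)phenyl trifluoromethanesulfonate | COCOc1c(CC=C(C)C)ccc([Si](C)(C)C)c1OS(=O)(=O)C(F)(F)F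
A8 | alternative 2 | 3-(methoxymethoxy)-4-(3-methylbut-2-en-1-yl)benzyne | COCOC1=C(CC=C(C)C)C=CC#C1
A9 | alternative 3 | methyl 6-[2-({[tert-butyl(dimethyl)silyl]oxy}methyl)-6-(methoxymethoxy)-4-methylphenoxy]-2-hydroxy-3-(3-methylbut-2-en-1-yl)benzoate | COC(=O)c1c(O)c(CC=C(C)C)ccc1Oc1c(OCOC)cc(C)cc1CO[Si](C)(C)C(C)(C)C
A10 | alternative 3 | 3-[2-({[tert-butyl(dimethyl)silyl]oxy}methyl)-6-(methoxymethoxy)-4-methylphenoxy]prop-2-ynal | O=CC#COc1c(OCOC)cc(C)cc1CO[Si](C)(C)C(C)(C)C
A11 | alternative 3 | methyl 7-methyl-3-oxooct-6-enoate | COC(=O)CC(=O)CCC=C(C)C
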